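The constants were drawn at random within sensible limits, and the outcome is calculated.

The ratio that opens these flasks is the rate at which Q passes to Q.Z over the rate at which it passes to Q.G, and at the start of elm it is 1.9.

    Q + Z → Q.Z (k1 = 0.12 L mol⁻¹ s⁻¹)
    Q + G → Q.G (k2 = 0.20 L mol⁻¹ s⁻¹)
    Q.Z → J (k3 = 0.020 s⁻¹)

| flask | Q | Z | G | time |
|---|---|---|---|---|
| elm | 0.050 M | 0.150 M | 0.0475 M | 40 s |
| birch | 0.050 M | 0.200 M | 0.0475 M | 40 s |
| larch | 0.050 M | 0.250 M | 0.0475 M | 40 s |

1. which of the two there is more of at the end, elm (Q.Z / J)
2. which of the two there is more of at the end, birch (Q.Z / J)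
3. which of the two there is more of at the end, larch (Q.Z / J)
4. final Q.Z, as a percentage of the Q charged, in elm
5. final Q.Z, as a percentage of the Q charged, in birch
6. final Q.Z, as a percentage of the Q charged, in larch

I hold [Z] and [G] at their charges as a rough reckoning, so that Q in elm falls by a factor of e in 36.4 s. This Q time, the reciprocal of the two first-order constants added, is what I carry. Q.Z has a lifetime of 50.0 s, longer than the Q time of elm and longer than the 40 s run, so I expect Q.Z to stay ahead of J there.

The formula for the middle species of two consecutive first-order steps, with Q shared in each flask by that flask's own opening ratio, gives Q.Z at 27.9 % in elm, 33.3 % in birch and 37.4 % in larch. For J it gives 15.7 %, 19.6 % and 22.9 %, each lower than its Q.Z.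

The forecast also names Q.Z, Q.Z and Q.Z, with Q.Z at 26.8 %, 32.2 % and 36.5 %, on the ground that “less than half is lost to J”. In elm my figure stands 1.1 percentage points above it.

The flask gives Q.Z at 26.7 % in elm, 32.1 % in birch and 36.4 % in larch, with J at 15.1 %, 18.9 % and 22.2 %, so the forecast holds on each count. In elm, each step taken net, Q.Z is made 3.19 times as fast as it is used up at 14.5 s and 1.08 times as fast at 40.0 s. A neighbour of elm with 0.26 M of Z shortens the Q time from 36.4 s to 24.6 s, which reckons to 38.1 % of Q.Z; that flask ends at 37.1 %.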